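L is what you want from the ochre flask, and this is what stands before you:

the same everywhere: G 0.25 mM
- ochre: D 0.50 M; X 0.65 M; the very flask that is asked about, followed so far
- red: D 0.25 M; X 0.65 M; run made earlier
- flask: D 0.50 M; X 0.650 M; time 40 h

- ochre (time / h: L / %): 3.00: 8.5; 8.00: 17.1; 15.0: 17.0; 25.0: 15.1
- red (time / h: L / %): 1.00: 2.7; 3.00: 8.6; 5.00: 14.9; 8.00: 18.7

(scatter of a reading: 1 percentage point)

- Friday's: change nothing and wait 3.0 d more
- Wednesday's: at 40 h add X, 50.0% of the amount charged, then wait 3.0 d
- Tuesday's: at 40 h take out 90% of the L then present, then wait 3.0 d
- Sunday's: at 40 h add G, 100% of the amount charged, then wait 3.0 d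

- a species is counted by the D in it: one Q counts as two
- L that was removed still counts
- the numbers in the tables scatter with a standard deviation of 1 percentage point
- candidate steps: D + G <-> G + E; G + E <-> Z; X + Z -> G + L; G -> J; D + L -> Q
- additions bring no volume worth counting

- L, in percent of the D first charged, at 40 h
- the remedy with the largest gain of L, or "none" below 2 percentage points (Friday's / Wednesday's / Tuesday's / Sunday's / none)
- L present, with what was taken out counted in, in percent of the D first charged, after Friday's
- L present, with what was taken out counted in, in percent of the D first charged, after Tuesday's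

The ochre readings hold a contradiction: L stands at 17.1% after 8.00 h and at 17.0% after 15.0 h, yet the L standing there accounts for 13.2% of the X charged. So the L standing in the ochre flask accounts for less X than was charged, and the stall needs another explanation. The later readings clear it up, for L then goes down with X still in hand, so making has faded and something eats L; the card offers G → J for the first and D + L → Q for the second.

Once making has faded, take the rate as dL/dt = −fL, so that L(t) = L(t₀)·exp(−f(t − t₀)). Here f is the fall constant of L 0.0119 h⁻¹, a pseudo-first-order constant read from the last two ochre readings. It is a rough reading, since the drop of 1.9 percentage points stands against a scatter of 1 point per reading.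

Carried forward, my reckoning for the ochre flask gives 12.6% at 40 h, 5.38% after Friday's and 11.9% after Tuesday's. Wednesday's adds X, which the flask has in hand, so you should pick Sunday's, which restarts the making.

The forecast gives 12.8%, 5.9%, 12.1% and Sunday's, saying “which means the catalyst has died”.

The flask gives 10.9%, 5.33% and 10.2%, and Sunday's is best with a gain of 10 points.

    D + G ⇌ G + E (K = 5.20, k = 9.60 M⁻¹ min⁻¹)
    G + E ⇌ Z (K = 2.20 M⁻¹, k = 34.0 M⁻¹ min⁻¹)
    X + Z → G + L (k = 55.0 M⁻¹ min⁻¹)
    G → J (k = 0.00200 min⁻¹)
    D + L → Q (k = 0.00880 M⁻¹ min⁻¹)

The fall is the step D + L → Q, which is one part of the loss: the ochre flask without it stands at 48.7% at 40 h instead of 10.9%. The gain of Sunday's comes with the step G → J as its largest single effect: without that step the ochre flask gains 0.055 points from Sunday's instead of 10 points. Put on the ochre flask's 10.9% at 40 h, f gives 4.66% after Friday's, where the flask stands at 5.33%. Scaled by the D charged, f becomes 0.00593 h⁻¹ for the red flask, which takes its 21.6% at 8.00 h to 17.9% at 40 h, where the red flask stands at 19.3%.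

The runs are calculated on assumed constants; scatter was added.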